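A direct plan would make the three rings one by one and join them by two acid chloride esterifications. Ring A would get its carboxyl by Vilsmeier formylation of 1,2,5-trimethoxy-3-methylbenzene A1 and Pinnick oxidation, and ring B would be carried as a formyl-masked, O-benzylated acid. The ring C phenol A4 would come from a photochemical Wolff rearrangement and vinylketene benzannulation of diazoketone A2 with siloxyalkyne A3, and the tribenzyl tridepside A5 would be hydrogenolysed at the end.
Its weakest steps would be:
- the benzannulation of A2 with A3: about six operations (olefination, diazo transfer, ynol ether, photolysis, Mitsunobu benzylation, desilylation) for what is only a protected orsellinate, resting on an ester-substituted vinylketene that is untried and can isomerise or close to a pyranone;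
- the formylation of A1: a Dakin oxidation, a methylation, the formylation and an oxidation for one benzoic acid, with a regiochemistry (between CH3 and OCH3, not between two OCH3) that is predicted, not secured;
- the benzylation, oxidation and silyl steps around A4 and A5, which form no bond of the skeleton, and the late union of two hindered fragments under base, where a phenoxide could scramble aryl esters.

**Retrosynthetic overview**
Rings B and C are both orsellinoyl units: ring carbons C1–C6, the carboxyl carbon and the methyl carbon form one unbranched 3,5,7-trioxooctanoyl chain. Each ring is therefore cut at its ring bond C1–C6 (aldol), which leads back to one diketo-dioxinone that is used twice; ring B is cut in addition at the acyl C–O bond of its ester (ketene + O–H).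
Ring C closes first, by aldol aromatisation with the dioxinone ring kept and opening of the resulting acetonide by benzyl oxide. Ring B closes second: the acylketene from the same dioxinone is trapped by the 4-OH of ring C, so the B–C depside bond and ring B arise in one operation, with both new phenols free.
Ring A is bought, not built: one directed lithiation puts the methyl group on 2,4,5-trimethoxybenzoic acid, and its acid chloride takes the only unchelated hydroxyl of the didepside; hydrogenolysis of one benzyl ester ends the route.
The design needs no photochemical benzannulation, no formylation of uncertain regiochemistry and no protecting group on any phenol.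

Key step: step 4

Remark: the target is achiral (no stereocentre), so no step has to control configuration; all starting materials named below are taken to be commercial.

Step 1
Reactants: 1 2,2,6-trimethyl-4H-1,3-dioxin-4-one; 2 acetyl chloride
Product: 4 2,2-dimethyl-6-(2-oxopropyl)-4H-1,3-dioxin-4-one, via lithium dienolate 3 (not isolated)
Conditions: 1 (2 equiv), LiN(SiMe3)2 (2 equiv), THF, −78 °C; 2 (1 equiv), −78 °C; aq HCl (1 M)
Reagents that add atoms: lithium bis(trimethylsilyl)amide [Li]N([Si](C)(C)C)[Si](C)(C)C (lithium of 3 only; no atoms in 4)
Why: Vinylogous Claisen-type C-acylation: the amide base removes a proton from the 6-methyl group and the acid chloride acylates dienolate 3 at its exocyclic carbon; 1 and the base are used in twofold amount because 4 is more acidic than 1 and consumes one equivalent of 3.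

Step 2
Reactants: 4 2,2-dimethyl-6-(2-oxopropyl)-4H-1,3-dioxin-4-one; 5 N-methoxy-N-methylacetamide
Product: 7 6-(2,4-dioxopentyl)-2,2-dimethyl-4H-1,3-dioxin-4-one, via dilithium dianion 6 (not isolated)
Conditions: LiN(i-Pr)2 (2.2 equiv), THF, −78 °C; 5, −78 → −20 °C; aq HCl (1 M)
Reagents that add atoms: lithium diisopropylamide [Li]N(C(C)C)C(C)C (lithium of 6 only; no atoms in 7)
Why: Crossed Claisen condensation of a 1,3-dicarbonyl-type dianion: the second deprotonation takes place at the terminal methyl group, this more basic carbanion adds to the N-methoxy-N-methylamide, and the chelated tetrahedral adduct releases the new ketone only on acidic work-up, so over-addition and proton exchange with the product should not interfere.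

Step 3
Reactants: 7 6-(2,4-dioxopentyl)-2,2-dimethyl-4H-1,3-dioxin-4-one; 8 benzyl alcohol
Product: 11 benzyl 2,4-dihydroxy-6-methylbenzoate, via aldol adduct 9 (not isolated), via benzodioxinone 10 (not isolated)
Conditions: Et3N (2 equiv), CH2Cl2, rt; evaporate from PhMe (removal of water); then 8 (3 equiv), NaH (2.5 equiv), THF, 0 → 50 °C; aq HCl (1 M)
Reagents that add atoms: none
Why: Base-mediated aldol aromatisation of a diketo-dioxinone followed by alkoxide opening of the resulting salicylate acetonide (transesterification): triethylamine lets C5 of the dioxinone, the α-carbon of its vinylogous enolate, add to the terminal ketone (6-exo-trig) to give 9, which loses water and enolises to benzodioxinone 10, and NaOCH2Ph then adds to the lactone carbonyl and expels acetone, so that ring C arrives with both phenols free and its carboxyl already protected.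

Step 4
Reactants: 7 6-(2,4-dioxopentyl)-2,2-dimethyl-4H-1,3-dioxin-4-one; 11 benzyl 2,4-dihydroxy-6-methylbenzoate
Product: 15 benzyl 4-[(2,4-dihydroxy-6-methylbenzoyl)oxy]-2-hydroxy-6-methylbenzoate, via acylketene 12 (not isolated), via aryl triketo ester 13 (not isolated), via aldol adduct 14 (not isolated)
Conditions: 11 (1 equiv, 0.5 M), PhMe, 110 °C, slow addition of 7 (1.3 equiv); cool; Et3N (1.5 equiv), CH2Cl2, 0 °C → rt; then CF3CO2H, rt
Reagents that add atoms: none
Why: Proposed new method: the closest known reaction type is the thermolysis of diketo-dioxinones in the presence of alcohols followed by aldol aromatisation to resorcylate esters, joined to the known acetoacetylation of phenols by dioxinone-derived acylketenes; new is a phenol as the trap, so that the ester made is the B–C depside bond and the aldol substrate is an aryl triketo ester. Retro-[4+2] loss of acetone from 7 gives acylketene 12, and the free 4-OH of 11 adds to its ketene carbon through a hydrogen-bonded six-membered transition state to give aryl 3,5,7-trioxooctanoate 13 (acyl C–O bond of the depside). Triethylamine then lets the C2 enolate of 13 close ring B by a 6-exo-trig aldol addition onto the C7 ketone (ring bond C1–C6) to 14, and acid removes water, after which the two remaining ring ketones enolise to the 2- and 4-hydroxyl groups of the arene. The carbinol centre of 14 is lost on dehydration, so no stereocentre has to be controlled. The step needs the 4-OH and not the 2-OH of 11 to add (the 2-OH is held in a hydrogen bond to the benzyl ester carbonyl), trapping to outrun closure of 12 onto its own enol oxygen to a 4-hydroxypyran-2-one (11 is kept concentrated and 7 is added slowly), and aldol closure to outrun Claisen or lactone closure with loss of the aryloxide (amine base, aprotic solvent, no alcohol or alkoxide present). Because the phenols of ring B do not exist while the ketene is present, they cannot be acylated, and 15 should emerge with no protecting group on any hydroxyl.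

Step 5
Reactants: 16 2,4,5-trimethoxybenzoic acid; 17 iodomethane
Product: 19 3,4,6-trimethoxy-2-methylbenzoic acid, via dilithiated benzoate 18 (not isolated)
Conditions: s-BuLi (2.2 equiv), TMEDA (2.2 equiv), THF, −78 °C, 16 added last; 17 (excess), −78 °C → rt; aq HCl
Reagents that add atoms: sec-butyllithium [Li]C(C)CC (lithium of 18 only; no atoms in 19)
Why: Directed ortho-metalation of an unprotected benzoic acid: the base bound to the lithium carboxylate removes H6, the only hydrogen ortho to the carboxylate and also flanked by the C5 methoxy group, in preference to H3 between two methoxy groups, which has no carboxylate to guide the base, and iodomethane alkylates aryllithium 18; inverse addition at −78 °C suppresses attack of the alkyllithium on the carboxylate.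

Step 6
Reactants: 19 3,4,6-trimethoxy-2-methylbenzoic acid; 15 benzyl 4-[(2,4-dihydroxy-6-methylbenzoyl)oxy]-2-hydroxy-6-methylbenzoate
Product: 21 benzyl 2-hydroxy-4-({2-hydroxy-6-methyl-4-[(3,4,6-trimethoxy-2-methylbenzoyl)oxy]benzoyl}oxy)-6-methylbenzoate, via acid chloride 20 (not isolated)
Conditions: 19 (1.05 equiv), (COCl)2, DMF (cat.), CH2Cl2, 0 °C → rt, evaporate; then 15 (1 equiv), Et3N, DMAP (cat.), CH2Cl2, −20 → 0 °C
Reagents that add atoms: oxalyl chloride O=C(Cl)C(=O)Cl (chlorine of 20 only; none remains in 21)
Why: Acylation of a phenol by an acid chloride: of the three hydroxyl groups of 15 only the 4-OH of ring B is not held in a hydrogen bond to an ortho ester carbonyl, and it is the most acidic (para to the ester), so one equivalent of the hindered chloride 20 at low temperature should take it alone, while the 2,6-disubstituted depside carbonyl resists transacylation.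

Step 7
Reactants: 21 benzyl 2-hydroxy-4-({2-hydroxy-6-methyl-4-[(3,4,6-trimethoxy-2-methylbenzoyl)oxy]benzoyl}oxy)-6-methylbenzoate
Product: 22 2-hydroxy-4-({2-hydroxy-6-methyl-4-[(3,4,6-trimethoxy-2-methylbenzoyl)oxy]benzoyl}oxy)-6-methylbenzoic acid (CNP0328932.0)
Conditions: H2 (1 atm), 10% Pd/C, EtOAc, rt
Reagents that add atoms: none
Why: Catalytic hydrogenolysis cleaves the single benzyl ester at its benzylic C–O bond, while aryl esters, aryl methyl ethers and free phenols are inert; there is no stereocentre to set.

**Compound list**

1 | 2,2,6-trimethyl-4H-1,3-dioxin-4-one | CC1=CC(=O)OC(C)(C)O1 | starting material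
2 | acetyl chloride | CC(=O)Cl | starting material
3 | lithium 2,2-dimethyl-6-methylidene-6H-1,3-dioxin-4-olate (lithium dienolate of 1) | [Li+].C=C1C=C([O-])OC(C)(C)O1 | intermediate
4 | 2,2-dimethyl-6-(2-oxopropyl)-4H-1,3-dioxin-4-one | CC(=O)CC1=CC(=O)OC(C)(C)O1 | intermediate
5 | N-methoxy-N-methylacetamide | CC(=O)N(C)OC | starting material
6 | dilithium dianion of 4 (enolate across the ring-side CH2–C(O) unit, carbanion at the terminal CH3) | [Li+].[Li+].[CH2-]C([O-])=CC1=CC(=O)OC(C)(C)O1 | intermediate
7 | 6-(2,4-dioxopentyl)-2,2-dimethyl-4H-1,3-dioxin-4-one | CC(=O)CC(=O)CC1=CC(=O)OC(C)(C)O1 | intermediate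
8 | benzyl alcohol | OCc1ccccc1 | starting material
9 | 5-hydroxy-2,2,5-trimethyl-5,6-dihydro-4H-1,3-benzodioxine-4,7(8H)-dione (racemic) | CC1(O)CC(=O)CC2=C1C(=O)OC(C)(C)O2 | intermediate
10 | 7-hydroxy-2,2,5-trimethyl-4H-1,3-benzodioxin-4-one | Cc1cc(O)cc2OC(C)(C)OC(=O)c12 | intermediate
11 | benzyl 2,4-dihydroxy-6-methylbenzoate (benzyl orsellinate) | Cc1cc(O)cc(O)c1C(=O)OCc1ccccc1 | intermediate
12 | 3,5,7-trioxooct-1-en-1-one (acylketene) | CC(=O)CC(=O)CC(=O)C=C=O | intermediate
13 | 4-[(benzyloxy)carbonyl]-3-hydroxy-5-methylphenyl 3,5,7-trioxooctanoate | CC(=O)CC(=O)CC(=O)CC(=O)Oc1cc(C)c(C(=O)OCc2ccccc2)c(O)c1 | intermediate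
14 | benzyl 2-hydroxy-4-[(2-hydroxy-2-methyl-4,6-dioxocyclohexane-1-carbonyl)oxy]-6-methylbenzoate (racemic, mixture of diastereomers) | CC1(O)CC(=O)CC(=O)C1C(=O)Oc1cc(C)c(C(=O)OCc2ccccc2)c(O)c1 | intermediate
15 | benzyl 4-[(2,4-dihydroxy-6-methylbenzoyl)oxy]-2-hydroxy-6-methylbenzoate (benzyl lecanorate) | Cc1cc(O)cc(O)c1C(=O)Oc1cc(C)c(C(=O)OCc2ccccc2)c(O)c1 | intermediate
16 | 2,4,5-trimethoxybenzoic acid | COc1cc(OC)c(C(=O)O)cc1OC | starting material
17 | iodomethane | CI | starting material
18 | lithium 2-lithio-3,4,6-trimethoxybenzoate | [Li+].[Li]c1c(OC)c(OC)cc(OC)c1C(=O)[O-] | intermediate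
19 | 3,4,6-trimethoxy-2-methylbenzoic acid | COc1cc(OC)c(C(=O)O)c(C)c1OC | intermediate
20 | 3,4,6-trimethoxy-2-methylbenzoyl chloride | COc1cc(OC)c(C(=O)Cl)c(C)c1OC | intermediate
21 | benzyl 2-hydroxy-4-({2-hydroxy-6-methyl-4-[(3,4,6-trimethoxy-2-methylbenzoyl)oxy]benzoyl}oxy)-6-methylbenzoate | COc1cc(OC)c(C(=O)Oc2cc(C)c(C(=O)Oc3cc(C)c(C(=O)OCc4ccccc4)c(O)c3)c(O)c2)c(C)c1OC | intermediate
22 | 2-hydroxy-4-({2-hydroxy-6-methyl-4-[(3,4,6-trimethoxy-2-methylbenzoyl)oxy]benzoyl}oxy)-6-methylbenzoic acid (CNP0328932.0) | COc1cc(OC)c(C(=O)Oc2cc(C)c(C(=O)Oc3cc(C)c(C(=O)O)c(O)c3)c(O)c2)c(C)c1OC | target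

**Step count and risks**

Total step count: 7. Longest linear sequence: 6 steps (steps 1, 2, 3, 4, 6 and 7); step 5 is a one-step branch.

Steps most likely to fail:

Step 4 (proposed new method).
- What may go wrong: the phenol may add to the acylketene more slowly than an alcohol, or the aryl ester may revert to the ketene on prolonged heating, so that the ketene closes onto its own enol oxygen to a pyranone. In the base stage the aryloxide may be expelled by lactone or Claisen closure instead of the aldol closure.
- Fallback (known chemistry): ring B is taken from a second molecule of 11, and the two ester bonds are made in the reverse order by classical acylations. It sets out from 11 and 20.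
- Acylation of the free 4-OH of 11 with 20 (Et3N, DMAP, CH2Cl2) should give benzyl 2-hydroxy-6-methyl-4-[(3,4,6-trimethoxy-2-methylbenzoyl)oxy]benzoate F1.
- Hydrogenolysis (H2, Pd/C, EtOAc) should give 2-hydroxy-6-methyl-4-[(3,4,6-trimethoxy-2-methylbenzoyl)oxy]benzoic acid F2.
- Condensation of F2 with the 4-OH of a further equivalent of 11 by (CF3CO)2O in toluene (mixed anhydride, chelated 2-hydroxyl groups left alone) should give 21, where the fallback rejoins the route before step 7.

Step 6.
- What may go wrong: acylation may go beyond the 4-OH of ring B once DMAP activates the chelated hydroxyls, the orsellinoyl group may migrate between phenoxides under base, or the hindered chloride may react too slowly.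
- Fallback: ring A is attached while ring B has a single free hydroxyl and its salicylate unit is tied up as an acetonide. It sets out from 10, which is isolated after the triethylamine stage of step 3.
- Acylation of its only hydroxyl with 20 (Et3N, DMAP, CH2Cl2) should give 2,2,5-trimethyl-4-oxo-4H-1,3-benzodioxin-7-yl 3,4,6-trimethoxy-2-methylbenzoate F3.
- Irradiation of F3 at 300 nm with 11 in CH2Cl2 expels acetone, and the quinoketene is trapped by the free 4-OH of 11 under neutral conditions to give 21, where the fallback rejoins the route before step 7.

Step 5.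
- What may go wrong: H3 between the two methoxy groups may be removed in competition with H6, or the alkyllithium may attack the carboxylate or displace the ortho methoxy group.
- Fallback: catalytic carboxylate-directed C–H methylation of 16 (Pd(OAc)2, MeB(OH)2, benzoquinone, Ag2CO3, K2HPO4, t-BuOH, 100 °C). The cyclopalladation can reach only the single C–H ortho to the carboxyl. It sets out from 16 and comes back at 19 directly, with no new compound (F0).

**Further compounds**

F1 | step 4 | benzyl 2-hydroxy-6-methyl-4-[(3,4,6-trimethoxy-2-methylbenzoyl)oxy]benzoate | COc1cc(OC)c(C(=O)Oc2cc(C)c(C(=O)OCc3ccccc3)c(O)c2)c(C)c1OC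
F2 | step 4 | 2-hydroxy-6-methyl-4-[(3,4,6-trimethoxy-2-methylbenzoyl)oxy]benzoic acid | COc1cc(OC)c(C(=O)Oc2cc(C)c(C(=O)O)c(O)c2)c(C)c1OC
F3 | step 6 | 2,2,5-trimethyl-4-oxo-4H-1,3-benzodioxin-7-yl 3,4,6-trimethoxy-2-methylbenzoate | COc1cc(OC)c(C(=O)Oc2cc(C)c3C(=O)OC(C)(C)Oc3c2)c(C)c1OC
F0 | step 5 | none | none
A1 | direct plan | 1,2,5-trimethoxy-3-methylbenzene | COc1cc(C)c(OC)c(OC)c1
A2 | direct plan | benzyl (2E)-5-diazo-3-methyl-4-oxopent-2-enoate | [N-]=[N+]=CC(=O)/C(C)=C/C(=O)OCc1ccccc1
A3 | direct plan | (triisopropylsilyloxy)ethyne | C#CO[Si](C(C)C)(C(C)C)C(C)C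
A4 | direct plan | benzyl 2-(benzyloxy)-4-hydroxy-6-methylbenzoate | Cc1cc(O)cc(OCc2ccccc2)c1C(=O)OCc1ccccc1
A5 | direct plan | benzyl 2-(benzyloxy)-4-({2-(benzyloxy)-6-methyl-4-[(3,4,6-trimethoxy-2-methylbenzoyl)oxy]benzoyl}oxy)-6-methylbenzoate | COc1cc(OC)c(C(=O)Oc2cc(C)c(C(=O)Oc3cc(C)c(C(=O)OCc4ccccc4)c(OCc4ccccc4)c3)c(OCc3ccccc3)c2)c(C)c1OC
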